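The genkwanin half (unit I) is cut in its pyranone. There the carbonyl carbon C4 hangs on C4a, which lies between two oxygen-bearing A-ring carbons, C5 (OH) and C8a (O1), with the 7-OMe para to it. The A ring is therefore a symmetrical 2-iodo-5-methoxyresorcinol, C4 is carbon monoxide, and C2/C3 are a terminal aryl alkyne. One palladium-catalysed carbonylative alkynylation–cyclisation forms C4a–C4, C4–C3 and O1–C2 and closes ring C of unit I; either hydroxyl gives the same 5-OH/7-OMe pattern. The alkyne partner is 7,4'-di-O-benzyl-8-(4-ethynylphenoxy)apigenin, made from apigenin by benzylation, Elbs oxidation, SNAr etherification and Ohira–Bestmann homologation.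

Key step: step 8

Remark: the target has no stereocentre and no configurationally stable axis (the diaryl ether rotates freely), so it is achiral and no stereocontrol is needed. Locants: unit I = 5-hydroxy-7-methoxyflavone half (plain and single-primed), unit II = apigenin half (double- and triple-primed); the ether joins C4' of unit I to C8'' of unit II.

Design remark: the carbonyl-chelated 5''-OH of the alkyne is left free, since it is not nucleophilic. The two reactive phenols are benzyl ethers that fall together in the last step. The cheap iodide is used as the free symmetrical diol, freshly made and in excess, so that its possible hydrodeiodination does not consume the alkyne.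

Step 1
Reactants: 1 apigenin
Product: 2 7-(benzyloxy)-2-[4-(benzyloxy)phenyl]-5-hydroxy-4H-chromen-4-one
Conditions: BnBr (2.2 equiv), K2CO3, DMF, rt → 40 °C
Reagents that add atoms: benzyl bromide, BrCc1ccccc1
Why: Williamson etherification alkylates the 7- and 4'-phenoxides, while the 5-OH, hydrogen-bonded to the C4 carbonyl, should stay free under mild carbonate conditions.

Step 2
Reactants: 2 7-(benzyloxy)-2-[4-(benzyloxy)phenyl]-5-hydroxy-4H-chromen-4-one
Product: 4 7-(benzyloxy)-2-[4-(benzyloxy)phenyl]-5,8-dihydroxy-4H-chromen-4-one, via potassium 8-sulfate 3 (not isolated)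
Conditions: K2S2O8, aq. KOH/pyridine, 0 °C → rt; acidify to pH 5, remove unchanged 2; then aq. HCl, Na2SO3, 85 °C
Reagents that add atoms: potassium peroxodisulfate, [K+].[K+].[O-]S(=O)(=O)OOS(=O)(=O)[O-]
Why: Elbs persulfate oxidation: peroxodisulfate attacks the 5-phenoxide at its free para position C8, and acid hydrolysis of the aryl sulfate releases the 8-OH, conditions that aryl benzyl ethers should tolerate.

Step 3
Reactants: 4 7-(benzyloxy)-2-[4-(benzyloxy)phenyl]-5,8-dihydroxy-4H-chromen-4-one; 5 4-fluorobenzaldehyde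
Product: 6 4-({7-(benzyloxy)-2-[4-(benzyloxy)phenyl]-5-hydroxy-4-oxo-4H-chromen-8-yl}oxy)benzaldehyde
Conditions: K2CO3 (1.5 equiv), degassed DMF, 95 °C, Ar
Reagents that add atoms: none
Why: SNAr (addition–elimination): the non-chelated, more acidic 8-phenoxide displaces fluoride para to the formyl group, while the carbonyl-chelated 5-OH stays unreactive, the same selectivity as in 8-O-alkylation of 5,8-dihydroxyflavones.

Step 4
Reactants: 6 4-({7-(benzyloxy)-2-[4-(benzyloxy)phenyl]-5-hydroxy-4-oxo-4H-chromen-8-yl}oxy)benzaldehyde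
Product: 7 7-(benzyloxy)-2-[4-(benzyloxy)phenyl]-8-(4-ethynylphenoxy)-5-hydroxy-4H-chromen-4-one
Conditions: dimethyl (1-diazo-2-oxopropyl)phosphonate, K2CO3 (3 equiv), MeOH/THF, 0 °C → rt
Reagents that add atoms: dimethyl (1-diazo-2-oxopropyl)phosphonate, COP(=O)(OC)C(=[N+]=[N-])C(C)=O
Why: Seyferth–Gilbert homologation in the Ohira–Bestmann form converts the non-enolisable aryl aldehyde into the terminal alkyne under carbonate/methanol conditions that the flavone and the benzyl ethers should survive.

Step 5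
Reactants: 8 5-methoxyresorcinol
Product: 9 1-methoxy-3,5-bis(methoxymethoxy)benzene
Conditions: NaH (2.4 equiv), MOMCl (2.4 equiv), DMF, 0 °C → rt
Reagents that add atoms: chloromethyl methyl ether, COCCl
Why: O-alkylation of both phenoxides installs the two acetal ethers that serve as ortho-directing groups in the next step.

Step 6
Reactants: 9 1-methoxy-3,5-bis(methoxymethoxy)benzene
Product: 11 2-iodo-5-methoxy-1,3-bis(methoxymethoxy)benzene, via aryllithium 10 (not isolated)
Conditions: n-BuLi, THF, 0 °C; then I2, −78 °C → rt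
Reagents that add atoms: iodine, II
Why: Directed ortho-metalation: C2, flanked by two chelating OMOM groups, should be deprotonated in preference to C4/C6, and iodinolysis of the aryllithium fixes the iodine between the two oxygens.

Step 7
Reactants: 11 2-iodo-5-methoxy-1,3-bis(methoxymethoxy)benzene
Product: 12 2-iodo-5-methoxybenzene-1,3-diol
Conditions: conc. HCl (cat.), MeOH, rt, dark; used promptly
Reagents that add atoms: none
Why: Acid-catalysed acetal exchange with methanol removes both MOM groups, and the mild, iodide-free acid should avoid protodeiodination of the electron-rich aryl iodide.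

Step 8
Reactants: 7 7-(benzyloxy)-2-[4-(benzyloxy)phenyl]-8-(4-ethynylphenoxy)-5-hydroxy-4H-chromen-4-one; 12 2-iodo-5-methoxybenzene-1,3-diol; 13 carbon monoxide
Product: 16 7-(benzyloxy)-2-[4-(benzyloxy)phenyl]-5-hydroxy-8-[4-(5-hydroxy-7-methoxy-4-oxo-4H-chromen-2-yl)phenoxy]-4H-chromen-4-one (7'',4'''-di-O-benzyl target), via ynone 14 (not isolated), via enaminone 15 (not isolated)
Conditions: PdCl2(dppf) (5 mol %), CO (1 atm), Et2NH/DMF (1:1, degassed), 60 °C; 12 in 1.5-fold excess
Reagents that add atoms: none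
Why: Pd(0) inserts into the C–I bond of 12, CO migratory insertion gives the 2,6-dihydroxy-4-methoxybenzoyl–Pd(II) species, and amine-assisted alkynyl transfer from 7 followed by reductive elimination forms C4a–C4 and C4–C3 in ynone 14. Diethylamine then adds to the ynone to give β-amino enone 15, whose amine-bearing carbon (the future C2) is attacked by an ortho hydroxyl in a 6-endo-trig addition–elimination that expels Et2NH, forms O1–C2 and closes the pyranone of unit I. The closest known reaction is the Pd-catalysed carbonylative Sonogashira annulation of ortho-iodophenols with terminal aryl acetylenes in secondary amines, an established flavone synthesis. The step needs CO insertion to outrun direct alkynylation and six-membered closure to outrun 5-exo aurone formation: the electron-rich, doubly ortho-substituted aryl–Pd should migrate to CO quickly under copper-free conditions, and the enaminone places the electrophilic carbon at C2. Regiochemistry of closure is no issue because the C1 and C3 hydroxyls of 12 are symmetry-equivalent, so either gives the 5-OH/7-OMe pattern, while the chelated 5''-OH and the benzyl ethers of 7 are spectators. No stereocentre is formed.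

Step 9
Reactants: 16 7-(benzyloxy)-2-[4-(benzyloxy)phenyl]-5-hydroxy-8-[4-(5-hydroxy-7-methoxy-4-oxo-4H-chromen-2-yl)phenoxy]-4H-chromen-4-one
Product: 17 5,7-dihydroxy-8-[4-(5-hydroxy-7-methoxy-4-oxo-4H-chromen-2-yl)phenoxy]-2-(4-hydroxyphenyl)-4H-chromen-4-one
Conditions: H2 (1 atm), 10% Pd/C, THF/MeOH, rt
Reagents that add atoms: none
Why: Catalytic hydrogenolysis should cleave the two aryl benzyl ethers, while the flavone C2=C3 bonds, the diaryl ether and the methyl ether are expected to be inert at balloon pressure and room temperature.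

Compound list
1 | apigenin, 5,7-dihydroxy-2-(4-hydroxyphenyl)-4H-chromen-4-one | O=c1cc(-c2ccc(O)cc2)oc2cc(O)cc(O)c12 | starting material
2 | 7-(benzyloxy)-2-[4-(benzyloxy)phenyl]-5-hydroxy-4H-chromen-4-one (7,4'-di-O-benzylapigenin) | O=c1cc(-c2ccc(OCc3ccccc3)cc2)oc2cc(OCc3ccccc3)cc(O)c12 | intermediate
3 | potassium 7-(benzyloxy)-2-[4-(benzyloxy)phenyl]-5-hydroxy-4-oxo-4H-chromen-8-yl sulfate; formed in the flask | O=c1cc(-c2ccc(OCc3ccccc3)cc2)oc2c(OS(=O)(=O)[O-])c(OCc3ccccc3)cc(O)c12.[K+] | intermediate
4 | 7-(benzyloxy)-2-[4-(benzyloxy)phenyl]-5,8-dihydroxy-4H-chromen-4-one | O=c1cc(-c2ccc(OCc3ccccc3)cc2)oc2c(O)c(OCc3ccccc3)cc(O)c12 | intermediate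
5 | 4-fluorobenzaldehyde | O=Cc1ccc(F)cc1 | starting material
6 | 4-({7-(benzyloxy)-2-[4-(benzyloxy)phenyl]-5-hydroxy-4-oxo-4H-chromen-8-yl}oxy)benzaldehyde | O=Cc1ccc(Oc2c(OCc3ccccc3)cc(O)c3c(=O)cc(-c4ccc(OCc5ccccc5)cc4)oc23)cc1 | intermediate
7 | 7-(benzyloxy)-2-[4-(benzyloxy)phenyl]-8-(4-ethynylphenoxy)-5-hydroxy-4H-chromen-4-one | C#Cc1ccc(Oc2c(OCc3ccccc3)cc(O)c3c(=O)cc(-c4ccc(OCc5ccccc5)cc4)oc23)cc1 | intermediate
8 | 5-methoxyresorcinol, 5-methoxybenzene-1,3-diol | COc1cc(O)cc(O)c1 | starting material
9 | 1-methoxy-3,5-bis(methoxymethoxy)benzene | COCOc1cc(OC)cc(OCOC)c1 | intermediate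
10 | [4-methoxy-2,6-bis(methoxymethoxy)phenyl]lithium; formed in the flask | [Li]c1c(OCOC)cc(OC)cc1OCOC | intermediate
11 | 2-iodo-5-methoxy-1,3-bis(methoxymethoxy)benzene | COCOc1cc(OC)cc(OCOC)c1I | intermediate
12 | 2-iodo-5-methoxybenzene-1,3-diol | COc1cc(O)c(I)c(O)c1 | intermediate
13 | carbon monoxide | [C-]#[O+] | starting material
14 | 3-[4-({7-(benzyloxy)-2-[4-(benzyloxy)phenyl]-5-hydroxy-4-oxo-4H-chromen-8-yl}oxy)phenyl]-1-(2,6-dihydroxy-4-methoxyphenyl)prop-2-yn-1-one; formed in the flask | COc1cc(O)c(C(=O)C#Cc2ccc(Oc3c(OCc4ccccc4)cc(O)c4c(=O)cc(-c5ccc(OCc6ccccc6)cc5)oc34)cc2)c(O)c1 | intermediate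
15 | (E)-3-[4-({7-(benzyloxy)-2-[4-(benzyloxy)phenyl]-5-hydroxy-4-oxo-4H-chromen-8-yl}oxy)phenyl]-3-(diethylamino)-1-(2,6-dihydroxy-4-methoxyphenyl)prop-2-en-1-one; formed in the flask, E geometry expected | COc1cc(O)c(C(=O)/C=C(/N(CC)CC)c2ccc(Oc3c(OCc4ccccc4)cc(O)c4c(=O)cc(-c5ccc(OCc6ccccc6)cc5)oc34)cc2)c(O)c1 | intermediate
16 | 7-(benzyloxy)-2-[4-(benzyloxy)phenyl]-5-hydroxy-8-[4-(5-hydroxy-7-methoxy-4-oxo-4H-chromen-2-yl)phenoxy]-4H-chromen-4-one | COc1cc(O)c2c(=O)cc(-c3ccc(Oc4c(OCc5ccccc5)cc(O)c5c(=O)cc(-c6ccc(OCc7ccccc7)cc6)oc45)cc3)oc2c1 | intermediate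
17 | 5,7-dihydroxy-8-[4-(5-hydroxy-7-methoxy-4-oxo-4H-chromen-2-yl)phenoxy]-2-(4-hydroxyphenyl)-4H-chromen-4-one (achiral) | COc1cc(O)c2c(=O)cc(-c3ccc(Oc4c(O)cc(O)c5c(=O)cc(-c6ccc(O)cc6)oc45)cc3)oc2c1 | target

Total step count: 9. Longest linear sequence: 6 steps (steps 1, 2, 3, 4, 8, 9 from apigenin); the iodide branch (steps 5–7) joins at step 8.

Steps most likely to fail

Step 8. The acyl-palladium stage may lose out to hydrodeiodination of the very electron-rich iodide or to direct, CO-free alkynylation, and ring closure may leak into the five-membered (aurone) mode. The fallback is the classical chalcone route without palladium and sets out from aldehyde 6. Claisen–Schmidt condensation of 6 with commercial 2'-hydroxy-4',6'-dimethoxyacetophenone (KOH, EtOH/THF, rt) should give (E)-3-[4-({7-(benzyloxy)-2-[4-(benzyloxy)phenyl]-5-hydroxy-4-oxo-4H-chromen-8-yl}oxy)phenyl]-1-(2-hydroxy-4,6-dimethoxyphenyl)prop-2-en-1-one F1. Oxidative cyclisation with catalytic I2 in DMSO at 120 °C should then give 7-(benzyloxy)-2-[4-(benzyloxy)phenyl]-8-[4-(5,7-dimethoxy-4-oxo-4H-chromen-2-yl)phenoxy]-5-hydroxy-4H-chromen-4-one F2. BCl3 in CH2Cl2 (−78 → 0 °C) should cleave both benzyl ethers and, through chelation to the C4 carbonyl, only the 5-OMe of unit I, so the fallback comes back to the route at target 17.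

Step 2. Conversion may stay low because the phenoxide of 2 dissolves poorly in aqueous alkali, over-oxidation to the 5,8-quinone may occur, and a benzyl ether may be partly lost during the acid hydrolysis of the sulfate. The fallback is formylation/Dakin oxidation and sets out from apigenin 1. Duff formylation (hexamethylenetetramine, AcOH, 100 °C; then aq. HCl) should give 8-formylapigenin F3, to be separated from any 6-isomer. Benzylation (BnBr, K2CO3, DMF) should give 7-(benzyloxy)-2-[4-(benzyloxy)phenyl]-5-hydroxy-4-oxo-4H-chromene-8-carbaldehyde F4. Baeyer–Villiger (Dakin-type) oxidation with mCPBA in CH2Cl2 should give 7-(benzyloxy)-2-[4-(benzyloxy)phenyl]-5-hydroxy-4-oxo-4H-chromen-8-yl formate F5, and methanolysis (K2CO3, MeOH) comes back to the route at 4.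

Step 3. Attack of the doubly ortho-substituted 8-phenoxide may be sluggish, and at the temperature required the 5,8-hydroquinone system may be oxidised by traces of air or be arylated at O5 as well. The fallback replaces addition–elimination by copper catalysis and sets out from 4: Ullmann-type O-arylation with commercial 4-iodobenzaldehyde (CuI, picolinic acid, K3PO4, DMSO, 80 °C, Ar) should give aldehyde 6 directly, so it comes back at 6 and makes no new compound F0.

Further compounds
F1 | step 8 | (E)-3-[4-({7-(benzyloxy)-2-[4-(benzyloxy)phenyl]-5-hydroxy-4-oxo-4H-chromen-8-yl}oxy)phenyl]-1-(2-hydroxy-4,6-dimethoxyphenyl)prop-2-en-1-one | COc1cc(O)c(C(=O)/C=C/c2ccc(Oc3c(OCc4ccccc4)cc(O)c4c(=O)cc(-c5ccc(OCc6ccccc6)cc5)oc34)cc2)c(OC)c1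
F2 | step 8 | 7-(benzyloxy)-2-[4-(benzyloxy)phenyl]-8-[4-(5,7-dimethoxy-4-oxo-4H-chromen-2-yl)phenoxy]-5-hydroxy-4H-chromen-4-one | COc1cc(OC)c2c(=O)cc(-c3ccc(Oc4c(OCc5ccccc5)cc(O)c5c(=O)cc(-c6ccc(OCc7ccccc7)cc6)oc45)cc3)oc2c1
F3 | step 2 | 5,7-dihydroxy-2-(4-hydroxyphenyl)-4-oxo-4H-chromene-8-carbaldehyde (8-formylapigenin) | O=Cc1c(O)cc(O)c2c(=O)cc(-c3ccc(O)cc3)oc12
F4 | step 2 | 7-(benzyloxy)-2-[4-(benzyloxy)phenyl]-5-hydroxy-4-oxo-4H-chromene-8-carbaldehyde | O=Cc1c(OCc2ccccc2)cc(O)c2c(=O)cc(-c3ccc(OCc4ccccc4)cc3)oc12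
F5 | step 2 | 7-(benzyloxy)-2-[4-(benzyloxy)phenyl]-5-hydroxy-4-oxo-4H-chromen-8-yl formate | O=COc1c(OCc2ccccc2)cc(O)c2c(=O)cc(-c3ccc(OCc4ccccc4)cc3)oc12
F0 | step 3 | none | none
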